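## The problem

Locants used throughout: ring A (cycloheptane) C2(Me)–C3–C4–C5–C6–C10(Me2)–C11; ring B (cyclopentane) C5–C6–C7–C8–C9(Me)(OH); bridge C11=C12–C13; ring C (cyclohexane) C14–C15(Me)–C21–C22–C23–C24(Me)(OH); ring D (oxepanone) C15–C16–C17–C18(=O)–C19(Me2)–O20–C21.

The target 48 is a C30 triterpenoid in which a cis-fused bicyclo[5.3.0]decane (rings A and B) and a trans-fused oxepanone–cyclohexane (rings D and C) are joined by an exocyclic trisubstituted alkene C11=C12 and one methylene, C13. The alkene is Z: C13 sits on the side of the quaternary C10, the more crowded side, so its geometry cannot be left to thermodynamic control. The eight stereocentres form two sets (C2, C5, C6, C9 and C14, C15, C21, C24) that are too far apart to influence each other, so each half has to be made enantiopure and the halves joined late. In the left half the C9 carbinol can direct reduction of the ring fusion (C5, C6), but C2 is remote and needs reagent control. In the right half the C21 oxygen can steer C15, and the axial C15 methyl of the trans-fused bicycle can then steer C24 and C14. The two tertiary alcohols, the C2–H next to C11 and the alkene rule out strong acid at any stage and base once C11 is a ketone. The feature that opens the key step is the quaternary C10 lying between C11 and the ring-fusion carbon C6. If C6–C10–C11 is a gem-dimethylcyclopropane, the bonds C11–C2 and C6–C5 carry the two vinyl arms, and C3–C4 is the bond made by a divinylcyclopropane ring expansion.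

## Retrosynthesis

The C18 ketone cannot coexist with the organolithium chemistry of the fragment union. Target 48 is therefore traced to triol 47, whose only oxidisable hydroxyl is the secondary C18 carbinol, and 47 to its tris-silyl ether 46.

The C12–C13 bond of 46 is cut to give alkenyl boronate 24 and primary iodide 42. Cutting C11=C12 instead (olefination of a ketone by a right-half ylide) would give mixtures or the less hindered isomer. Cutting C13–C14 would require a Z-allylic halide that is prone to isomerise. A Zweifel coupling through alkyllithium 43 and boronate complex 44 is stereospecific with inversion. The E boronate 24, the isomer expected on steric grounds (boron anti to C10), therefore delivers the contra-steric Z alkene. The forward reaction needs clean iodine–lithium exchange and an anti elimination.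

Boronate 24 is traced to ketone 22 by removal of C12 (boron–Wittig olefination). Ketone 22 comes from hydroxy ketone 21, and 21 from diol 20. The cis ring fusion of 20 arises by hydrogenating C5=C6 of diene diol 19, where both hydroxyls sit on one face. Diol 19 comes from alcohol 18, and 18 from diene 16 by hydroboration of the trisubstituted C11=C2 alkene, which places oxygen on C11 and hydrogen on C2. Diene 16 has two alkenes of clearly different substitution, which is what makes this ordering possible.

Key disconnection: in 16 the C3–C4 bond is cut and C6–C11 reconnected, leading to cis-divinylcyclopropane 15 and its accessible trans isomer 14. Ring-closing metathesis or an enolate-based cut of ring A would need separate installation of the gem-dimethyl quaternary carbon next to a tetrasubstituted alkene. Here C10 is simply the spectator carbon of the cyclopropane, and the seven-membered ring is reduced to a three-membered ring on a cyclopentane. The forward reaction must funnel every cyclopropane diastereomer into one diene.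

Precursor 14 is traced to spiro ketone 13 (methylenation, C5=C4). Ketone 13 comes from dienone 10 by isopropylidene transfer from ylide 12, made from sulfonium salt 11 (bonds C6–C10 and C10–C11). Dienone 10 comes from silyloxy ketone 6 and methacrolein 7 by aldol condensation (C6=C11). The ketone in 13 has no α-hydrogen, which makes the hindered methylenation tolerable.

Ketone 6 is traced through hydroxy ketone 5, diol 4 and epoxy alcohol 3 to cyclopentenol 2, the ring-closing metathesis product of (R)-linalool 1. The chiral pool supplies C9 in high enantiomeric purity, which a catalytic oxidation of a small cyclic trisubstituted alkene would not guarantee.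

Iodide 42 is traced to diol iodide 41 and triol 40. The C13 hydroxymethyl group and the C14 stereocentre of 40 come from hydroboration of the exocyclic methylene of 38 (through borane 39). The C24 carbinol of 38 comes from methyl addition to bicyclic enone 37.

Ring D of 37 is opened at O20–C19 to epoxy alcohol 36, made from hydroxy enone 35. The ring is closed before the methyl addition because only the locked trans-fused bicycle fixes the C15 methyl axial, which is what controls C24 and C14.

Enone 35 comes from silyl ether 34, and 34 from silyl enol ether 31 by a Mannich methylenation (C14=C13). Enol ether 31 comes from enone 28 and bromide 29 (through Grignard reagent 30) by conjugate addition anti to the C21 silyloxy group (C15–C16). Enone 28 is reached from 2-methylcyclohex-2-enone 25 through alcohol 26 and silyl ether 27.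

## Roads not taken

Alternative 1: Rings A and B would be cut back to an anisole. Diazoketone A1 would be decomposed by the chiral dirhodium tetracarboxylate Rh2(S-PTTL)4 (divalent rhodium). The carbene adds to the ipso and free ortho carbons and the norcaradiene opens to dihydroazulenone A2. Its merits are real: both rings form in one step from a flat arene, A2 is reached in fewer steps than diene 16, and the C9 ketone and a masked C11 ketone are already in place. Its weak points are specific to this target. The step sets only C5. C10 carries one methyl and must be quaternised later next to a ring-fusion alkene. C9, C6 and C2 have to be relayed from C5 through a triene that must be reduced selectively. Enantioselective intramolecular Buchner reactions of simple diazoketones on a tetrasubstituted arene are not reliably selective. In step count to the bicyclic core Alternative 1 is better. Against that the chosen plan has the C9 configuration from the chiral pool, both quaternary carbons (C9, C10) in place, and only two alkenes of clearly different reactivity in 16.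

Alternative 2: The cut is at C15–C16 and C13–C14. A chiral N-heterocyclic carbene complex of monovalent copper (from CuBr·SMe2) would add 4-methylpent-3-enylmagnesium bromide to enone ketal A3, and the magnesium enolate would be alkylated by the left-half allylic bromide A4 to give A5. It is the most convergent plan: the C15 quaternary centre and the fragment union come in one flask, without organolithium steps or extra protecting groups, and in overall step count it is better than the chosen route. Three points weigh against it. Bromide A4 must carry the contra-steric Z alkene, and primary allylic bromides of this type drift to the less hindered isomer by ionisation. A magnesium enolate next to a fresh quaternary carbon must be alkylated by a bulky electrophile. Ring D must then be built on A5 in the presence of the C11=C12 alkene, so epoxidation has to distinguish two trisubstituted alkenes. The chosen route also makes C15–C16 by conjugate addition, but under substrate control from C21. It fixes the alkene geometry by a stereospecific inversion and finishes ring D before the union.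

Alternative 3: Rings C and D would be cut at O20–C19 and C14–C15. TMSOTf with a hindered pyridine base would activate the terminal epoxide of bis-epoxy β-keto ester A6, the internal epoxide oxygen would attack C19, and the enol carbon would open the epoxonium ion to give A7. One cascade closes two rings and sets C14, C15 and C21, and as a way to the right half it is shorter than steps 16–26 of the chosen route. It is weaker in three respects. It addresses only the half without the gem-dimethylcycloheptane and leaves the Z alkene unsolved. A7 carries an enolisable β-keto ester next to the carbonyl that must receive the C24 methyl. The cascade has to be endo-selective twice. The chosen plan pays with more steps on the right half, each an ordinary transformation with C24 and C14 set on a locked bicycle. The cascade could replace those steps without touching the key disconnection.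

Key step: step 9

Remarks on the chemistry:
- Compounds 13 and 14 are written as the cyclopropane diastereomer expected to predominate (isopropenyl anti to C5, C10 anti to the silyloxy group); the other cyclopropane diastereomers are carried along, because step 9 erases both cyclopropane stereocentres.
- From 36 onward C18 is carried as both epimers (left open in the SMILES), because step 29 turns it into the ketone.
- The not-isolated species 8, 9, 23, 32, 33 and 45 are diastereomer mixtures at centres that disappear in the same step.

## Route

Step 1
Reactants: 1 (R)-linalool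
Product: 2 (R)-1-methylcyclopent-2-en-1-ol
Conditions: second-generation Grubbs catalyst RuCl2(=CHPh)(H2IMes)(PCy3) (1 mol%), CH2Cl2, 25 °C
Reagents that add atoms: none
Why: Ring-closing metathesis of the 1,6-diene with loss of isobutene; the tertiary carbinol stereocentre is a spectator and becomes C9.

Step 2
Reactants: 2 (R)-1-methylcyclopent-2-en-1-ol
Product: 3 cis-2,3-epoxy-1-methylcyclopentan-1-ol (epoxide oxygen syn to the hydroxyl)
Conditions: VO(acac)2 (2 mol%), t-BuOOH, CH2Cl2, 0 → 25 °C
Reagents that add atoms: tert-butyl hydroperoxide, CC(C)(C)OO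
Why: Hydroxyl-directed vanadium-catalysed epoxidation of a cyclic allylic alcohol delivers oxygen to the face of the hydroxyl.

Step 3
Reactants: 3 cis-2,3-epoxy-1-methylcyclopentan-1-ol
Product: 4 (1R,2S)-1-methylcyclopentane-1,2-diol
Conditions: LiAlH4, Et2O, 0 → 25 °C
Reagents that add atoms: none
Why: Hydride opens the epoxide by SN2 attack at the carbon remote from the quaternary carbinol, leaving the cis-1,2-diol; the tertiary centre is not touched.

Step 4
Reactants: 4 (1R,2S)-1-methylcyclopentane-1,2-diol
Product: 5 (R)-2-hydroxy-2-methylcyclopentanone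
Conditions: IBX, EtOAc, 75 °C
Reagents that add atoms: none
Why: IBX oxidises the secondary hydroxyl of a 1,2-diol to the α-hydroxy ketone without C–C cleavage; the tertiary alcohol is inert.

Step 5
Reactants: 5 (R)-2-hydroxy-2-methylcyclopentanone
Product: 6 (R)-2-methyl-2-(triethylsilyloxy)cyclopentanone
Conditions: Et3SiOTf, 2,6-lutidine, CH2Cl2, −78 → 0 °C
Reagents that add atoms: triethylsilyl trifluoromethanesulfonate, CC[Si](CC)(CC)OS(=O)(=O)C(F)(F)F
Why: Silyl triflate with a hindered base silylates tertiary alcohols; triethylsilyl is chosen because fluoride removes it later from a tertiary allylic position without acid.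

Step 6
Reactants: 6 (R)-2-methyl-2-(triethylsilyloxy)cyclopentanone; 7 methacrolein
Product: 10 (R,E)-2-methyl-5-(2-methylprop-2-enylidene)-2-(triethylsilyloxy)cyclopentanone, via lithium aldolate 8 (not isolated), via aldol mesylate 9 (not isolated)
Conditions: LiN(iPr)2, THF, −78 °C; 7; MsCl, −78 → 0 °C; DBU, 25 °C
Reagents that add atoms: none
Why: Directed aldol condensation: C6 is the only enolisable position, the lithium enolate adds 1,2 to the enal, and mesylation with E1cB elimination gives the more stable E dienone (isopropenyl anti to the carbonyl).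

Step 7
Reactants: 10 (R,E)-2-methyl-5-(2-methylprop-2-enylidene)-2-(triethylsilyloxy)cyclopentanone; 11 isopropyldiphenylsulfonium tetrafluoroborate
Product: 13 (5R)-1,1,5-trimethyl-2-(prop-1-en-2-yl)-5-(triethylsilyloxy)spiro[2.4]heptan-4-one (isopropenyl anti to the carbonyl carbon), via diphenylsulfonium isopropylide 12 (not isolated)
Conditions: 11, LiN(iPr)2, DME/CH2Cl2, −78 °C; then 10, −78 → −20 °C
Reagents that add atoms: none
Why: Isopropylidene transfer from a sulfonium ylide (Corey–Chaykovsky type): conjugate addition at C11 and 3-exo-tet closure at C6, the α,β-alkene of a dienone being the site attacked as in chrysanthemate syntheses; the cyclopropane configuration is inconsequential.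

Step 8
Reactants: 13 (5R)-1,1,5-trimethyl-2-(prop-1-en-2-yl)-5-(triethylsilyloxy)spiro[2.4]heptan-4-one
Product: 14 (5R)-1,1,5-trimethyl-4-methylidene-2-(prop-1-en-2-yl)-5-(triethylsilyloxy)spiro[2.4]heptane (trans: isopropenyl anti to the methylidene carbon)
Conditions: Ph3PCH3Br, KOtBu, toluene, 90 °C
Reagents that add atoms: methyltriphenylphosphonium bromide, C[P+](c1ccccc1)(c1ccccc1)c1ccccc1.[Br-]
Why: Salt-free Wittig methylenation under the forcing conditions known for ketones flanked by two quaternary carbons; the ketone has no α-hydrogen, so heat and alkoxide cannot enolise it.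

Step 9
Reactants: 14 (5R)-1,1,5-trimethyl-4-methylidene-2-(prop-1-en-2-yl)-5-(triethylsilyloxy)spiro[2.4]heptane
Product: 16 (3R)-3,6,8,8-tetramethyl-3-(triethylsilyloxy)-1,2,3,4,5,8-hexahydroazulene (rings A and B; alkenes C11=C2 and C5=C6), via cis-divinylcyclopropane 15 (not isolated)
Conditions: toluene, BHT (5 mol%), base-washed sealed tube, 160 °C
Reagents that add atoms: none
Why: Heating 14 homolyses the C6–C11 bond to a bis-allylic diradical (tertiary at C6) that recloses to the cis isomer 15, the known one-centre epimerisation by which trans isomers enter the divinylcyclopropane–cycloheptadiene rearrangement. Isomer 15 then undergoes the [3,3]-sigmatropic shift through the boat transition state, breaking C6–C11 and forming C3–C4, driven by release of cyclopropane strain. Ring A is closed in the sigmatropic step itself, as a ring expansion of the three-membered ring to the cyclohepta-1,4-diene, not by an end-to-end cyclisation. No stereocentre is formed: C6 and C11 become sp2, so all cyclopropane stereoisomers converge on 16, and C9 is a spectator under its silyl ether. The step needs the cis relation of the arms, supplied by the thermal equilibration, and a reactive alignment of both arms: ring B holds C5=C4 in the bisected orientation in which its π orbital overlaps the breaking bond, and both bonding termini are CH2 groups, so no inward substituent enters the boat. The selectivity that matters is against the homodienyl 1,5-hydrogen shift from a C10 methyl cis to a vinyl group; the diradical path should win through the extra substitution at C6 and its looser transition state. Acid-free glass protects the tertiary allylic silyl ether. The closest known reaction type is the thermal rearrangement of 2,2-dimethyl-1,3-divinylcyclopropanes to 6,6-dimethylcyclohepta-1,4-dienes.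

Step 10
Reactants: 16 (3R)-3,6,8,8-tetramethyl-3-(triethylsilyloxy)-1,2,3,4,5,8-hexahydroazulene
Product: 18 (2S,9R,11R)-C11 alcohol (H2 and the C11 hydroxyl on the face of the C9 oxygen; C5=C6 retained; C9 triethylsilyl ether), via dialkylborane 17 (not isolated)
Conditions: (IpcBH2)2·TMEDA [from (+)-α-pinene], BF3·OEt2, THF, 25 °C; 16, −25 → 0 °C; NaOH, H2O2
Reagents that add atoms: hydrogen peroxide, OO
Why: Asymmetric hydroboration–oxidation: boron adds to the less substituted C11 and hydrogen to C2 on the same face, and the tetrasubstituted C5=C6 alkene does not react. The borane antipode that gives (1S,2S)-trans-2-methylcycloalkanols from 1-methylcycloalkenes should select the face that makes C2 S; the minor diastereomer is removed by chromatography.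

Step 11
Reactants: 18 (2S,9R,11R)-C11 alcohol
Product: 19 (2S,9R,11R)-diene diol (free C9 and C11 hydroxyls; C5=C6)
Conditions: Bu4NF, THF, 25 °C
Reagents that add atoms: none
Why: Fluoride cleaves the tertiary triethylsilyl ether under non-acidic conditions, which avoids ionisation of the tertiary allylic alcohol.

Step 12
Reactants: 19 (2S,9R,11R)-diene diol
Product: 20 (2S,5R,6R,9R,11R)-cis-fused diol (H5 and H6 syn to the C9 hydroxyl)
Conditions: [Ir(cod)(PCy3)(py)]PF6 (5 mol%), H2 (1 atm), CH2Cl2, 0 → 25 °C
Reagents that add atoms: none
Why: Hydroxyl-directed hydrogenation of a tetrasubstituted alkene: the cationic iridium catalyst binds the allylic C9 hydroxyl and the homoallylic C11 hydroxyl, which lie on the same face, and delivers both hydrogens to C5 and C6 from that face.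

Step 13
Reactants: 20 (2S,5R,6R,9R,11R)-cis-fused diol
Product: 21 (2S,5R,6R,9R)-C11 ketone with free C9 hydroxyl
Conditions: Dess–Martin periodinane, NaHCO3, CH2Cl2, 0 °C
Reagents that add atoms: none
Why: Dess–Martin oxidation of the only secondary alcohol; the buffered, non-basic medium leaves the C2 stereocentre α to the new ketone intact.

Step 14
Reactants: 21 (2S,5R,6R,9R)-C11 ketone with free C9 hydroxyl
Product: 22 (2S,5R,6R,9R)-C11 ketone C9 triethylsilyl ether
Conditions: Et3SiOTf, 2,6-lutidine, CH2Cl2, −78 °C
Reagents that add atoms: triethylsilyl trifluoromethanesulfonate, CC[Si](CC)(CC)OS(=O)(=O)C(F)(F)F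
Why: Low-temperature silylation of the tertiary alcohol with a hindered pyridine base, which does not enolise the hindered ketone; the ether is needed for the organolithium step.

Step 15
Reactants: 22 (2S,5R,6R,9R)-C11 ketone C9 triethylsilyl ether
Product: 24 (E)-alkenyl pinacol boronate (C11=C12, boron anti to C10), via lithium diboryl alkoxide 23 (not isolated)
Conditions: CH2(Bpin)2, lithium 2,2,6,6-tetramethylpiperidide (LiTMP), THF, 0 °C; 22, −78 → 25 °C
Reagents that add atoms: bis(pinacolato)borylmethane, CC1(C)OB(CB2OC(C)(C)C(C)(C)O2)OC1(C)C
Why: Boron–Wittig olefination: the lithiated geminal diboronate adds to the ketone and syn B–O elimination leaves the remaining boryl group anti to the larger substituent, the quaternary C10. The stabilised carbanion is a weak base, which limits enolisation toward C2.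

Step 16
Reactants: 25 2-methylcyclohex-2-en-1-one
Product: 26 (R)-2-methylcyclohex-2-en-1-ol
Conditions: (S)-2-methyl-CBS-oxazaborolidine (10 mol%), BH3·SMe2, THF, −20 °C
Reagents that add atoms: none
Why: Corey–Bakshi–Shibata reduction of an α-substituted enone; the alkenyl carbon acts as the large group, which places hydride so that the R alcohol (future C21) results.

Step 17
Reactants: 26 (R)-2-methylcyclohex-2-en-1-ol
Product: 27 (R)-tert-butyldimethyl(2-methylcyclohex-2-enyloxy)silane
Conditions: t-BuMe2SiCl, imidazole, DMF, 25 °C
Reagents that add atoms: tert-butyldimethylsilyl chloride, CC(C)(C)[Si](C)(C)Cl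
Why: Standard silylation of a secondary alcohol; the bulky ether later directs the conjugate addition.

Step 18
Reactants: 27 (R)-tert-butyldimethyl(2-methylcyclohex-2-enyloxy)silane
Product: 28 (R)-4-(tert-butyldimethylsilyloxy)-3-methylcyclohex-2-en-1-one
Conditions: Rh2(cap)4 (cap = caprolactamate, 1 mol%), t-BuOOH, K2CO3, CH2Cl2, 25 °C
Reagents that add atoms: tert-butyl hydroperoxide, CC(C)(C)OO
Why: Allylic oxidation of the ring methylene next to the unsubstituted alkene carbon, the regiochemistry known for 1-methylcyclohexenes; the allylic C–H that bears the silyloxy group is shielded by the silyl group and the vinylic methyl.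

Step 19
Reactants: 28 (R)-4-(tert-butyldimethylsilyloxy)-3-methylcyclohex-2-en-1-one; 29 5-bromo-2-methylpent-2-ene
Product: 31 trimethylsilyl enol ether (C14=C24; C15 quaternary with methyl cis to the C21 silyloxy group), via homoprenylmagnesium bromide 30 (not isolated)
Conditions: 29, Mg, THF; CuBr·SMe2 (20 mol%), Me3SiCl, HMPA, THF, −78 °C; Et3N
Reagents that add atoms: chlorotrimethylsilane, C[Si](C)(C)Cl
Why: Copper-catalysed, chlorosilane-accelerated conjugate addition of a Grignard reagent to a β,β-disubstituted enone; attack anti to the γ-silyloxy group sets C15, and the enolate is captured regiospecifically as its silyl enol ether.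

Step 20
Reactants: 31 trimethylsilyl enol ether
Product: 34 α-methylene ketone (C14=C13H2, C24 ketone, C21 silyl ether), via Mannich base 32 (not isolated), via trimethylammonium iodide 33 (not isolated)
Conditions: CH2=NMe2 I (Eschenmoser's salt), CH2Cl2, 25 °C; MeI; DBU
Reagents that add atoms: N,N-dimethylmethyleneiminium iodide, C=[N+](C)C.[I-]
Why: Mannich reaction of the silyl enol ether at C14, then quaternisation and elimination; this fixes C13 on the hindered α-carbon, which a later enolisation of the ketone would not select.

Step 21
Reactants: 34 α-methylene ketone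
Product: 35 hydroxy enone (free C21 hydroxyl)
Conditions: HF (aq.), MeCN, 25 °C
Reagents that add atoms: none
Why: Acidic fluoride removes the secondary silyl ether without forming an alkoxide, which could add to the α-methylene ketone.

Step 22
Reactants: 35 hydroxy enone
Product: 37 bicyclic enone alcohol (rings C and D trans-fused; C18 hydroxyl as both epimers; C24 ketone; C14=C13H2), via epoxy alcohol 36 (not isolated)
Conditions: mCPBA, CH2Cl2, 0 °C; then CSA (10 mol%), 0 °C
Reagents that add atoms: 3-chloroperbenzoic acid, O=C(OO)c1cccc(Cl)c1
Why: The peracid epoxidises the electron-rich trisubstituted alkene and leaves the enone alone. Acid then opens the epoxide at the tertiary C19, which carries most of the positive charge, by 7-endo attack of the C21 hydroxyl with retention at C21, giving the trans-fused oxepane. The competing 6-exo opening at C18 is disfavoured electronically and is the point to watch.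

Step 23
Reactants: 37 bicyclic enone alcohol
Product: 38 bicyclic diol (C24 methyl carbinol with axial hydroxyl; C14=C13H2)
Conditions: MeLi, CeCl3, THF, −78 °C
Reagents that add atoms: methyllithium, [Li]C
Why: Organocerium 1,2-addition to the enone; in the locked trans-fused bicycle the axial C15 methyl blocks axial attack, so methyl enters equatorially and the C24 hydroxyl is axial, as in the target.

Step 24
Reactants: 38 bicyclic diol
Product: 40 triol (C13 primary alcohol; C14 hydrogen axial), via alkylborane 39 (not isolated)
Conditions: BH3·THF, 0 → 25 °C; NaOH, H2O2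
Reagents that add atoms: hydrogen peroxide, OO
Why: Anti-Markovnikov hydroboration–oxidation of the 1,1-disubstituted alkene. Borane approaches the face opposite the axial C15 methyl and the axial C24 hydroxyl, which flank C14 on the same side, so hydrogen ends axial at C14 and the C13 arm equatorial.

Step 25
Reactants: 40 triol
Product: 41 primary iodide diol
Conditions: I2, PPh3, imidazole, CH2Cl2, 0 → 25 °C
Reagents that add atoms: iodine, II
Why: Appel-type iodination is selective for the primary alcohol over the hindered secondary and the tertiary hydroxyls.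

Step 26
Reactants: 41 primary iodide diol
Product: 42 primary iodide bis(triethylsilyl) ether (O18 and O24 silylated)
Conditions: Et3SiOTf, 2,6-lutidine, CH2Cl2, −40 → 0 °C
Reagents that add atoms: triethylsilyl trifluoromethanesulfonate, CC[Si](CC)(CC)OS(=O)(=O)C(F)(F)F
Why: Silyl triflate silylates both the hindered secondary and the tertiary alcohol; the alkyl iodide is inert to these conditions.

Step 27
Reactants: 42 primary iodide bis(triethylsilyl) ether; 24 (E)-alkenyl pinacol boronate
Product: 46 coupled tris(triethylsilyl) ether (C11=C12 Z, C13 syn to C10), via alkyllithium 43 (not isolated), via boronate complex 44 (not isolated), via iodo boronate 45 (not isolated)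
Conditions: t-BuLi (2.1 equiv), Et2O, −78 °C; 24, THF, −78 °C; I2, MeOH, −78 °C; NaOMe, MeOH, −78 → 25 °C
Reagents that add atoms: none
Why: Zweifel olefination: iodine–lithium exchange, addition to boron, then iodine-induced 1,2-migration of the C13 alkyl group anti to the iodonium ion and anti elimination of boron and iodide. The sequence is stereospecific with inversion of the alkene geometry, so the E boronate gives the Z alkene.

Step 28
Reactants: 46 coupled tris(triethylsilyl) ether
Product: 47 triol (C9, C18 and C24 hydroxyls free)
Conditions: Bu4NF, THF, 50 °C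
Reagents that add atoms: none
Why: Fluoride removes all three triethylsilyl groups without acid, so neither tertiary alcohol nor the alkene is put at risk.

Step 29
Reactants: 47 triol
Product: 48 target (CNP0157787.1)
Conditions: Dess–Martin periodinane, NaHCO3, CH2Cl2, 0 → 25 °C
Reagents that add atoms: none
Why: Dess–Martin oxidation of the single secondary alcohol (either C18 epimer) to the ketone; the two tertiary alcohols cannot be oxidised and the buffered medium spares the alkene.

## Compound list

1 | (R)-linalool, (3R)-3,7-dimethylocta-1,6-dien-3-ol | C=C[C@](C)(O)CCC=C(C)C | starting material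
2 | (R)-1-methylcyclopent-2-en-1-ol | C[C@]1(O)C=CCC1 | intermediate
3 | cis-2,3-epoxy-1-methylcyclopentan-1-ol (1R carbinol, epoxide syn to OH) | C[C@]1(O)[C@H]2O[C@H]2CC1 | intermediate
4 | (1R,2S)-1-methylcyclopentane-1,2-diol | C[C@]1(O)[C@@H](O)CCC1 | intermediate
5 | (R)-2-hydroxy-2-methylcyclopentanone | C[C@]1(O)C(=O)CCC1 | intermediate
6 | (R)-2-methyl-2-(triethylsilyloxy)cyclopentanone | C[C@]1(O[Si](CC)(CC)CC)C(=O)CCC1 | intermediate
7 | methacrolein | C=C(C)C=O | starting material
8 | lithium aldolate of 6 and 7 (C6, C11 epimers) | [Li+].[O-]C(C(C)=C)C1CC[C@@](C)(O[Si](CC)(CC)CC)C1=O | intermediate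
9 | aldol mesylate (C6, C11 epimers) | CS(=O)(=O)OC(C(C)=C)C1CC[C@@](C)(O[Si](CC)(CC)CC)C1=O | intermediate
10 | (R,E)-2-methyl-5-(2-methylprop-2-enylidene)-2-(triethylsilyloxy)cyclopentanone | C=C(C)/C=C1\CC[C@@](C)(O[Si](CC)(CC)CC)C1=O | intermediate
11 | isopropyldiphenylsulfonium tetrafluoroborate | CC(C)[S+](c1ccccc1)c1ccccc1.F[B-](F)(F)F | starting material
12 | diphenylsulfonium isopropylide | C[C-](C)[S+](c1ccccc1)c1ccccc1 | intermediate
13 | (5R)-1,1,5-trimethyl-2-(prop-1-en-2-yl)-5-(triethylsilyloxy)spiro[2.4]heptan-4-one, isopropenyl anti to the carbonyl carbon | O=C1[C@](C)(O[Si](CC)(CC)CC)CC[C@@]12C(C)(C)[C@@H]2C(C)=C | intermediate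
14 | (5R)-1,1,5-trimethyl-4-methylidene-2-(prop-1-en-2-yl)-5-(triethylsilyloxy)spiro[2.4]heptane, trans arms | C=C1[C@](C)(O[Si](CC)(CC)CC)CC[C@@]12C(C)(C)[C@@H]2C(C)=C | intermediate
15 | cis-divinylcyclopropane, C11 epimer of 14 | C=C1[C@](C)(O[Si](CC)(CC)CC)CC[C@@]12C(C)(C)[C@H]2C(C)=C | intermediate
16 | (3R)-3,6,8,8-tetramethyl-3-(triethylsilyloxy)-1,2,3,4,5,8-hexahydroazulene | CC1=CC(C)(C)C2=C(CC1)[C@](C)(O[Si](CC)(CC)CC)CC2 | intermediate
17 | C11 alkyl(isopinocampheyl)borane | C[C@H]1CCC2=C(CC[C@@]2(C)O[Si](CC)(CC)CC)C(C)(C)[C@@H]1B[C@@H]1C[C@@H]2C[C@H]([C@H]1C)C2(C)C | intermediate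
18 | (2S,9R,11R)-C11 alcohol, C9 triethylsilyl ether, C5=C6 | C[C@H]1CCC2=C(CC[C@@]2(C)O[Si](CC)(CC)CC)C(C)(C)[C@@H]1O | intermediate
19 | (2S,9R,11R)-diene diol, C5=C6 | C[C@H]1CCC2=C(CC[C@@]2(C)O)C(C)(C)[C@@H]1O | intermediate
20 | (2S,5R,6R,9R,11R)-cis-fused diol | C[C@H]1CC[C@@H]2[C@@H](CC[C@@]2(C)O)C(C)(C)[C@@H]1O | intermediate
21 | (2S,5R,6R,9R)-C11 ketone, free C9 hydroxyl | C[C@H]1CC[C@@H]2[C@@H](CC[C@@]2(C)O)C(C)(C)C1=O | intermediate
22 | (2S,5R,6R,9R)-C11 ketone, C9 triethylsilyl ether | C[C@H]1CC[C@@H]2[C@@H](CC[C@@]2(C)O[Si](CC)(CC)CC)C(C)(C)C1=O | intermediate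
23 | lithium β,β-diboryl alkoxide (C11 epimers) | [Li+].C[C@H]1CC[C@@H]2[C@@H](CC[C@@]2(C)O[Si](CC)(CC)CC)C(C)(C)C1([O-])C(B1OC(C)(C)C(C)(C)O1)B1OC(C)(C)C(C)(C)O1 | intermediate
24 | (E)-alkenyl pinacol boronate, boron anti to C10 | C[C@H]1CC[C@@H]2[C@@H](CC[C@@]2(C)O[Si](CC)(CC)CC)C(C)(C)/C1=C/B1OC(C)(C)C(C)(C)O1 | intermediate
25 | 2-methylcyclohex-2-en-1-one | CC1=CCCCC1=O | starting material
26 | (R)-2-methylcyclohex-2-en-1-ol | CC1=CCCC[C@H]1O | intermediate
27 | (R)-tert-butyldimethyl(2-methylcyclohex-2-enyloxy)silane | CC1=CCCC[C@H]1O[Si](C)(C)C(C)(C)C | intermediate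
28 | (R)-4-(tert-butyldimethylsilyloxy)-3-methylcyclohex-2-en-1-one | CC1=CC(=O)CC[C@H]1O[Si](C)(C)C(C)(C)C | intermediate
29 | 5-bromo-2-methylpent-2-ene | CC(C)=CCCBr | starting material
30 | (4-methylpent-3-enyl)magnesium bromide | CC(C)=CCC[Mg]Br | intermediate
31 | trimethylsilyl enol ether, C15 methyl cis to the C21 silyloxy group | C[C@@]1(CCC=C(C)C)C=C(O[Si](C)(C)C)CC[C@H]1O[Si](C)(C)C(C)(C)C | intermediate
32 | Mannich base (C14 epimers) | C[C@@]1(CCC=C(C)C)C(CN(C)C)C(=O)CC[C@H]1O[Si](C)(C)C(C)(C)C | intermediate
33 | trimethylammonium iodide (C14 epimers) | [I-].C[C@@]1(CCC=C(C)C)C(C[N+](C)(C)C)C(=O)CC[C@H]1O[Si](C)(C)C(C)(C)C | intermediate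
34 | α-methylene ketone, C21 silyl ether | C[C@@]1(CCC=C(C)C)C(=C)C(=O)CC[C@H]1O[Si](C)(C)C(C)(C)C | intermediate
35 | hydroxy enone | C[C@@]1(CCC=C(C)C)C(=C)C(=O)CC[C@H]1O | intermediate
36 | epoxy alcohol (C18 epimers) | C[C@@]1(CCC2OC2(C)C)C(=C)C(=O)CC[C@H]1O | intermediate
37 | bicyclic enone alcohol, trans-fused rings C and D (C18 epimers) | C=C1[C@@]2(C)CCC(O)C(C)(C)O[C@@H]2CCC1=O | intermediate
38 | bicyclic diol, C24 hydroxyl axial (C18 epimers) | C=C1[C@@]2(C)CCC(O)C(C)(C)O[C@@H]2CC[C@]1(C)O | intermediate
39 | C13 alkylborane, drawn as RBH2 (C18 epimers) | BC[C@@H]1[C@@]2(C)CCC(O)C(C)(C)O[C@@H]2CC[C@]1(C)O | intermediate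
40 | triol with C13 primary alcohol (C18 epimers) | OC[C@@H]1[C@@]2(C)CCC(O)C(C)(C)O[C@@H]2CC[C@]1(C)O | intermediate
41 | primary iodide diol (C18 epimers) | IC[C@@H]1[C@@]2(C)CCC(O)C(C)(C)O[C@@H]2CC[C@]1(C)O | intermediate
42 | primary iodide bis(triethylsilyl) ether (C18 epimers) | IC[C@@H]1[C@@]2(C)CCC(O[Si](CC)(CC)CC)C(C)(C)O[C@@H]2CC[C@]1(C)O[Si](CC)(CC)CC | intermediate
43 | C13 alkyllithium (C18 epimers) | [Li]C[C@@H]1[C@@]2(C)CCC(O[Si](CC)(CC)CC)C(C)(C)O[C@@H]2CC[C@]1(C)O[Si](CC)(CC)CC | intermediate
44 | lithium alkenyl(alkyl)pinacolatoborate complex (C18 epimers) | [Li+].C[C@H]1CC[C@@H]2[C@@H](CC[C@@]2(C)O[Si](CC)(CC)CC)C(C)(C)/C1=C/[B-]1(C[C@@H]3[C@@]4(C)CCC(O[Si](CC)(CC)CC)C(C)(C)O[C@@H]4CC[C@]3(C)O[Si](CC)(CC)CC)OC(C)(C)C(C)(C)O1 | intermediate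
45 | β-iodo boronate, iodine on C11 anti to the migrated C13 group (C11, C12 and C18 open) | C[C@H]1CC[C@@H]2[C@@H](CC[C@@]2(C)O[Si](CC)(CC)CC)C(C)(C)C1(I)C(C[C@@H]1[C@@]2(C)CCC(O[Si](CC)(CC)CC)C(C)(C)O[C@@H]2CC[C@]1(C)O[Si](CC)(CC)CC)B1OC(C)(C)C(C)(C)O1 | intermediate
46 | coupled tris(triethylsilyl) ether, Z alkene (C18 epimers) | C[C@H]1CC[C@@H]2[C@@H](CC[C@@]2(C)O[Si](CC)(CC)CC)C(C)(C)/C1=C\C[C@@H]1[C@@]2(C)CCC(O[Si](CC)(CC)CC)C(C)(C)O[C@@H]2CC[C@]1(C)O[Si](CC)(CC)CC | intermediate
47 | triol (C18 epimers) | C[C@H]1CC[C@@H]2[C@@H](CC[C@@]2(C)O)C(C)(C)/C1=C\C[C@@H]1[C@@]2(C)CCC(O)C(C)(C)O[C@@H]2CC[C@]1(C)O | intermediate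
48 | CNP0157787.1 | C[C@H]1CC[C@@H]2[C@@H](CC[C@@]2(C)O)C(C)(C)/C1=C\C[C@@H]1[C@@]2(C)CCC(=O)C(C)(C)O[C@@H]2CC[C@]1(C)O | target

## Step count and least certain steps

Total: 29 steps. Longest linear sequence: 18 steps (steps 1–15, then 27–29); the right half (steps 16–26, 11 steps) joins at step 27.

Step 9 (key step). The trans isomer 14 may leak into the homodienyl 1,5-hydrogen shift, in which a hydrogen of the C10 methyl cis to a vinyl group moves to the alkene terminus and the cyclopropane opens to an acyclic triene. This would happen before one-centre epimerisation feeds the Cope path. The ring-held C5=C4 arm could also raise the barrier of the [3,3] shift enough for the two processes to overlap. Fallback, setting out from 6 and returning at 16, closes ring A by metathesis instead. Aldol condensation of 6 with acetone gives the isopropylidene ketone F1. Conjugate addition of CH2=CHMgBr with CuBr·SMe2 and trapping of the enolate with N-(5-chloro-2-pyridyl)bis(trifluoromethanesulfonimide) gives the enol triflate F2, which carries the C10 quaternary carbon with its vinyl group. Coupling with (3-methylbut-3-enyl)zinc bromide under Pd(PPh3)4 gives the triene F3. Ring-closing metathesis of F3 with the second-generation Grubbs catalyst forms C11=C2 and gives 16.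

Step 15. The ketone is flanked by a quaternary and a tertiary carbon. Addition of the lithiated diboronate may be slow enough that enolisation toward C2 competes, with loss of the C2 configuration, and the boronate may form as an E/Z mixture. Fallback, from 22 back to 24, makes the alkene first and the C–B bond second. Non-basic methylenation with Cp2Ti(μ-Cl)(μ-CH2)AlMe2 gives the exocyclic methylene compound F4. A palladium-catalysed boryl-Heck reaction (Pd2(dba)3, bulky triarylphosphine, B-chlorocatecholborane, Et3N) gives the alkenyl catechol boronate F5 with boron anti to C10. Exchange with pinacol gives 24.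

Step 27. Formation of the boronate complex between the β-branched alkyllithium 43 and the hindered alkenyl boronate may be incomplete, through protonation of 43 or silyl migration from O24. Stereospecificity may also erode if the iodonium ion at the congested C11 opens to a tertiary cation. Fallback, from 24 and 38 back to 46, replaces the 1,2-metallate rearrangement by a cross-coupling. Bromine adds to 24 to give the dibromo boronate F6, and NaOMe induces anti elimination to the alkenyl bromide F7, bromine syn to C10 (inversion). Diol 38 is silylated to the bis(triethylsilyl) ether F8 and hydroborated with 9-BBN to the B-alkyl-9-BBN F9. Suzuki–Miyaura coupling of F9 with F7 (Pd(dppf)Cl2, AsPh3, Cs2CO3, DMF/THF/H2O) proceeds with retention and gives 46.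

Step 10. Facial selectivity may be poor, because C9 is too remote to reinforce the reagent and the neopentyl-type C11 may force a higher temperature. Fallback, from 16 back to 21, sets C2 after the ring fusion. Hydroboration with BH3·SMe2 and oxidative work-up give the alcohol mixture F10. Dess–Martin oxidation gives the diene ketone F11 and Bu4NF the hydroxy ketone F12. Hydrogenation with [Ir(cod)(PCy3)(py)]PF6, directed by the C9 hydroxyl alone, gives 21 together with its C2 epimer F13. The two converge through their common enolate, first by equilibration with DBU. If the equilibrium lies on the wrong side, the lithium enolate is protonated kinetically from the exposed face with a hindered phenol.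

Step 12. The tertiary allylic alcohol may ionise or dehydrate under the acidic iridium hydride species, or the catalyst may deactivate before the hindered tetrasubstituted alkene is reduced. Fallback, from 18 back to 22, uses only the homoallylic C11 hydroxyl as the directing group and keeps C9 protected. Hydrogenation of 18 with [Ir(cod)(PCy3)(py)]B[3,5-(CF3)2C6H3]4 gives the cis-fused C11 alcohol silyl ether F14, and Dess–Martin oxidation of F14 gives 22. This also removes steps 11 and 14.

## Further compounds

F1 | step 9 | (R)-2-methyl-5-(propan-2-ylidene)-2-(triethylsilyloxy)cyclopentanone | CC(C)=C1CC[C@@](C)(O[Si](CC)(CC)CC)C1=O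
F2 | step 9 | (R)-5-methyl-2-(2-methylbut-3-en-2-yl)-5-(triethylsilyloxy)cyclopent-1-enyl triflate | C=CC(C)(C)C1=C(OS(=O)(=O)C(F)(F)F)[C@](C)(O[Si](CC)(CC)CC)CC1
F3 | step 9 | (R)-triene: 1-(2-methylbut-3-en-2-yl)-2-(3-methylbut-3-enyl)-3-methyl-3-(triethylsilyloxy)cyclopentene | C=CC(C)(C)C1=C(CCC(C)=C)[C@](C)(O[Si](CC)(CC)CC)CC1
F4 | step 15 | C11 exocyclic methylene compound, C9 triethylsilyl ether | C[C@H]1CC[C@@H]2[C@@H](CC[C@@]2(C)O[Si](CC)(CC)CC)C(C)(C)C1=C
F5 | step 15 | (E)-alkenyl catechol boronate | C[C@H]1CC[C@@H]2[C@@H](CC[C@@]2(C)O[Si](CC)(CC)CC)C(C)(C)/C1=C/B1Oc2ccccc2O1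
F6 | step 27 | C11,C12-dibromo pinacol boronate | C[C@H]1CC[C@@H]2[C@@H](CC[C@@]2(C)O[Si](CC)(CC)CC)C(C)(C)C1(Br)C(Br)B1OC(C)(C)C(C)(C)O1
F7 | step 27 | alkenyl bromide, bromine syn to C10 | C[C@H]1CC[C@@H]2[C@@H](CC[C@@]2(C)O[Si](CC)(CC)CC)C(C)(C)/C1=C\Br
F8 | step 27 | bis(triethylsilyl) ether of 38 | C=C1[C@@]2(C)CCC(O[Si](CC)(CC)CC)C(C)(C)O[C@@H]2CC[C@]1(C)O[Si](CC)(CC)CC
F9 | step 27 | B-alkyl-9-borabicyclo[3.3.1]nonane of the right half | C(B1C2CCCC1CCC2)[C@@H]1[C@@]2(C)CCC(O[Si](CC)(CC)CC)C(C)(C)O[C@@H]2CC[C@]1(C)O[Si](CC)(CC)CC
F10 | step 10 | C11 alcohols, both faces (C2 and C11 open), C9 triethylsilyl ether | CC1CCC2=C(CC[C@@]2(C)O[Si](CC)(CC)CC)C(C)(C)C1O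
F11 | step 10 | diene C11 ketone (C2 open), C9 triethylsilyl ether | CC1CCC2=C(CC[C@@]2(C)O[Si](CC)(CC)CC)C(C)(C)C1=O
F12 | step 10 | diene C11 ketone (C2 open), free C9 hydroxyl | CC1CCC2=C(CC[C@@]2(C)O)C(C)(C)C1=O
F13 | step 10 | C2 epimer of 21 | C[C@@H]1CC[C@@H]2[C@@H](CC[C@@]2(C)O)C(C)(C)C1=O
F14 | step 12 | cis-fused C11 alcohol, C9 triethylsilyl ether | C[C@H]1CC[C@@H]2[C@@H](CC[C@@]2(C)O[Si](CC)(CC)CC)C(C)(C)[C@@H]1O
A1 | alternative 1 | 1-diazo-4-(3-methoxy-2,4-dimethylphenyl)butan-2-one | [N-]=[N+]=CC(=O)CCc1ccc(C)c(OC)c1C
A2 | alternative 1 | 5-methoxy-4,6-dimethyl-3,8a-dihydro-2H-azulen-1-one | O=C1CCC2=C(C)C(OC)=C(C)C=C[C@@H]12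
A3 | alternative 2 | 4,4-ethylenedioxy-3-methylcyclohex-2-en-1-one | CC1=CC(=O)CCC12OCCO2
A4 | alternative 2 | left-half Z-allylic bromide, C9 triethylsilyl ether | C[C@H]1CC[C@@H]2[C@@H](CC[C@@]2(C)O[Si](CC)(CC)CC)C(C)(C)/C1=C\CBr
A5 | alternative 2 | coupled C24 ketone with C21 ketal and C18=C19 alkene | C[C@H]1CC[C@@H]2[C@@H](CC[C@@]2(C)O[Si](CC)(CC)CC)C(C)(C)/C1=C\C[C@@H]1[C@@](C)(CCC=C(C)C)C2(OCCO2)CCC1=O
A6 | alternative 3 | bis-epoxy β-keto ester, methyl ester | COC(=O)CC(=O)CC[C@H]1O[C@]1(C)CC[C@H]1OC1(C)C
A7 | alternative 3 | bicyclic hydroxy β-keto ester (rings C and D) | COC(=O)[C@@H]1[C@@]2(C)CC[C@@H](O)C(C)(C)O[C@@H]2CCC1=O
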